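## Structural features

The target is a depside: two benzene rings joined by one aryl ester, with no stereocentre. Ring A, numbered from the ester-bearing carbon C1, has hydroxyl groups at C2 and C6 on both sides of the ester oxygen, an acetyl group at C3 hydrogen-bonded to the C2 hydroxyl, and a pentyl chain at C4. Ring B, numbered from the carboxyl-bearing carbon C1, has a methoxy group at C2, a free hydroxyl at C4 and a propyl chain at C6. The fragile group is the aryl ester: it is an activated ester flanked by two free phenols that can take over the acyl group under base, both rings are oxidisable electron-rich phenols, and the methyl ketone is enolisable. The real difficulty is twofold. The ester joins a benzoic acid with two ortho substituents to a phenol with two ortho substituents, and the oxygen pattern of ring B (ether on the ortho oxygen, free para hydroxyl) is the reverse of what alkylation of a 2,4-dihydroxybenzoate delivers. The key step uses the fact that on ring B the carboxyl carbon C1 and the alkyl-bearing carbon C6 are neighbours, with the methoxy-bearing C2 beside C1. This is the pattern left when a 3-methoxyaryne takes a carbon nucleophile at the aryne carbon remote from the methoxy group and a carbonyl carbon at the one beside it. The propyl group is then read as a decarboxylated ethylmalonate carbon, so the ring B bonds C1–C(=O) and C6–Cα both arise by inserting the aryne into the C–C bond of a malonate that already carries ring A as its aryl ester.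

## Logic of the disconnections

**27 to 26.** The three O–CH2Ph bonds (ring A O2 and O6, ring B O4) are cut. All phenols stay masked to the end as ethers that leave under neutral hydrogenolysis, so no acid or base meets the free depside. The gain is that every earlier step runs on a substrate without acidic or nucleophilic phenols. The demand is that hydrogenolysis spares the aryl ketone and the aryl ester.

**26 to 25 to 24.** A carboxyl group is added back at the benzylic carbon of the propyl chain (C–CO2H bond), then its tert-butyl group (O–C bond). The extra carboxyl is what makes that carbon a malonate carbon in the key step. The demand is a decarboxylation of an α-arylalkanoic acid without base (radical conditions) and an ester cleavage that leaves the aryl ester alone (acidolysis of the tert-butyl ester).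

**24 to 12 and 21.** Two ring B bonds are cut: C6–Cα and C1–C(=O). Seen forwards, the aryne 22 released from 21 is inserted into the Cα–C(=O) bond of 12. The hindered ester is thereby made by C–C bond formation and the ortho relation of carboxyl and alkyl, with the methoxy group beside the carboxyl, follows from aryne polarisation. The gain is full convergence: ring A arrives complete, ring B arrives as a four-substituent aryne precursor. The demand is threefold: regioselective addition to 22, acyl transfer from the aryl ester and not the tert-butyl ester, and C–C cleavage of 23 faster than loss of the ring A aryloxide.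

**12 to 8 and 11.** The ester bond C(=O)–O(ring A) is cut at a stage where the acyl partner is an unhindered malonic half acid. The demand is only a carbodiimide coupling that tolerates the acidic malonate hydrogen.

**8 to 6 to 5 to 2 to 1.** The C3–acetyl bond is cut to a C3–Br bond, this to C3–H, the C1–O bond to C1–H, and the two O-benzyl bonds last. The symmetry of 5 is the reason for the order: the two free ring positions are equivalent, so bromination needs no regiocontrol, and the carbon between the two benzyloxy groups of 2 is the only doubly activated site for lithiation. The demand is a cross-coupling at a bromide with two ortho substituents.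

**11 to 9.** The Cα–CO2H bond is cut; an ester enolate and CO2 give the half acid in one step.

**21 to 20 to 19 to 17 to 15 to 14 to 13.** The O–Tf bond, the O–carbamoyl bond, the benzyl ether (exchanged for a triisopropylsilyl ether), the C2–Si bond, the carbamate and the silyl ether are cut in turn, ending at a symmetric diol that already holds the one methyl ether. The carbamate directs lithiation to the carbon between itself and the methoxy group, and the bulky silyl ether blocks the other two ring positions. The benzyl group enters only after the C–Si bond is set. A shorter-looking sequence from the symmetric dimethyl ether (silylation between the methoxy groups, benzylation, mono-demethylation, triflation) was rejected. Lithiation of a benzyl ether flanked by methoxy groups has no reliable site control, and no demethylating agent, Lewis acidic or nucleophilic, is safe for both a benzyl ether and an electron-rich aryl–silicon bond.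

## Other disconnections considered

**Alternative 1:** Ring A is cut at C2–C3 and C4–C5 (numbering from the ester-bearing carbon). Forwards, the diene 1-methoxy-1,3-bis[(trimethylsilyl)oxy]buta-1,3-dien-2-yl 4-(benzyloxy)-2-methoxy-6-propylbenzoate A2, which already carries ring B on its C2 oxygen, undergoes a Diels–Alder reaction with non-3-yn-2-one A3. Loss of one alkoxy group and desilylation would give 3-acetyl-2,6-dihydroxy-4-pentylphenyl 4-(benzyloxy)-2-methoxy-6-propylbenzoate A1.
- In favour: the ester C–O bond would be made by alkylating the carboxylate of 4-(benzyloxy)-2-methoxy-6-propylbenzoic acid A4 with an α-halo ketoester, which is insensitive to hindrance. The polarity of A2 and A3 matches the required regiochemistry. Ring A needs no protecting groups, and only one benzyl ether remains to be removed.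
- Against: ynones with an alkyl group on the β-carbon are weak dienophiles toward such silyl ketene acetal dienes. A2 places an acyloxy group between two silyloxy groups, so acyl shift to a neighbouring oxygen during formation or desilylation would scramble the ester position. A4 must still be made by a route of its own that solves the ring B oxygen pattern.
- Comparison: it equals the chosen plan in avoiding an esterification between two hindered partners, and it is better in protecting-group economy on ring A and in the final deprotection. It is weaker in convergence and in the expected rate of the cycloaddition, and it leaves the ring B problem unsolved, which the aryne insertion solves in the same step as the ester.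

**Alternative 2:** Ring B is cut at C1–C2 and C5–C6. Forwards, 3-acetyl-2,6-bis(benzyloxy)-4-pentylphenyl hex-2-ynoate A6, from 8 and the acetylenic acid, is heated with 1,1-dimethoxy-3-(trimethylsilyloxy)buta-1,3-diene A7. Cycloaddition, loss of one methoxy group and desilylation would give 3-acetyl-2,6-bis(benzyloxy)-4-pentylphenyl 4-hydroxy-2-methoxy-6-propylbenzoate A5.
- In favour: the reaction type is established for acetylenic esters and gives exactly the 2-methoxy-4-hydroxy-6-alkyl benzoate pattern. The ring B hydroxyl needs no protection. The ester is made from 8 and an unhindered acid. About three steps follow 8, and the whole six-step aryne precursor branch disappears.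
- Against: 3-alkyl propiolates react slowly and need temperatures at which A7 is short-lived, so a large excess and modest conversion are to be expected. The aryl ynoate A6 is open to conjugate addition and acyl transfer.
- Comparison: on step economy and on precedent this alternative is better than the chosen plan. On structural logic it is equal, since both make the ester before ring B is complete. The chosen plan has the advantage only in milder conditions for the ring-forming event and in independent variation of the two halves.

**Alternative 3:** The ester C–O bond and the ring B C1–C6 bond are cut. Forwards, thermolysis of 6-(2,4-dioxoheptyl)-2,2-dimethyl-4H-1,3-dioxin-4-one A9 releases an acylketene that 8 captures to give 3-acetyl-2,6-bis(benzyloxy)-4-pentylphenyl 3,5,7-trioxodecanoate A10. Aldol closure of its C2 onto the C7 ketone and dehydration would give 3-acetyl-2,6-bis(benzyloxy)-4-pentylphenyl 2,4-dihydroxy-6-propylbenzoate A8.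
- In favour: ketene capture is one of the best ways to acylate a hindered phenol, the aromatisation follows the biosynthetic logic, and ring B needs no protecting group.
- Against: A8 has both ring B oxygens free, and the target needs the methyl group on the chelated, less reactive ortho oxygen. The para hydroxyl would have to be protected, the ortho hydroxyl methylated under forcing basic conditions next to a base-sensitive aryl ester, and the para group removed again. In A10 the aryl ester is a good leaving group, so Claisen or pyrone closure with loss of the ring A aryloxide competes with the aldol. A9 needs several steps.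
- Comparison: it equals the chosen plan in making the hindered ester without a hindered esterification, and it is better in precedent for the ring-forming step. It is weaker on the oxygen pattern, which the aryne insertion sets directly, and it is not shorter once the extra protection and methylation steps are counted.

Key step: step 13

Remark 1: 5-methoxybenzene-1,3-diol (13) and tert-butyl butanoate (9) are taken as catalogue chemicals; 13 already holds the single methyl ether and 9 gives the malonic half acid in one step.

Remark 2: the structures of 12, 21 and 24 were checked atom by atom against the regiochemistry of the insertion and are used unchanged.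

Remark 3: with ring A numbered from the ester-bearing carbon, the cycloaddition of alternative 1 forms C2–C3 and C4–C5.

## Steps

Step 1
Reactants: 1 olivetol (5-pentylbenzene-1,3-diol)
Product: 2 1,3-bis(benzyloxy)-5-pentylbenzene
Conditions: BnBr (2.3 equiv), K2CO3, DMF, 60 °C
Reagents that add atoms: benzyl bromide, BrCc1ccccc1
Why: Williamson ether synthesis; both phenols are unhindered and O-alkylation dominates with carbonate in DMF.

Step 2
Reactants: 2 1,3-bis(benzyloxy)-5-pentylbenzene
Product: 5 2,6-bis(benzyloxy)-4-pentylphenol, via aryllithium 3 (not isolated), via dimethyl arylboronate 4 (not isolated)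
Conditions: n-BuLi (1.2 equiv), THF, 0 °C, 1 h; B(OMe)3, −78 °C to rt; AcOH, 30% H2O2, 0 °C to rt
Reagents that add atoms: hydrogen peroxide, OO
Why: Directed ortho-metalation at the only carbon flanked by two alkoxy groups, borylation of 3 and oxidative conversion of the C–B bond of 4 into C–O; a short lithiation at 0 °C limits deprotonation of the benzylic OCH2 groups.

Step 3
Reactants: 5 2,6-bis(benzyloxy)-4-pentylphenol
Product: 6 2,6-bis(benzyloxy)-3-bromo-4-pentylphenol
Conditions: NBS (1.0 equiv), MeCN, −20 °C to 0 °C, dark
Reagents that add atoms: N-bromosuccinimide, O=C1CCC(=O)N1Br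
Why: Electrophilic aromatic bromination; the two free ring positions are equivalent by symmetry and each is ortho and para to a benzyloxy group, so one equivalent should give a single monobromide.

Step 4
Reactants: 6 2,6-bis(benzyloxy)-3-bromo-4-pentylphenol
Product: 8 1-[2,4-bis(benzyloxy)-3-hydroxy-6-pentylphenyl]ethan-1-one, via aryl enol ether 7 (not isolated)
Conditions: Bu3Sn[C(OEt)=CH2] (1.5 equiv), PdCl2(PPh3)2 (5 mol %), toluene, 100 °C; then 1 M HCl, THF, rt
Reagents that add atoms: tributyl(1-ethoxyethenyl)stannane, CCCC[Sn](CCCC)(CCCC)C(=C)OCC; water, O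
Why: Migita–Kosugi–Stille coupling with an acetyl anion equivalent (the divalent palladium precatalyst is reduced in the flask to zerovalent palladium), then acid hydrolysis of enol ether 7; the free phenol and the benzyl ethers are inert to both stages.

Step 5
Reactants: 9 tert-butyl butanoate
Product: 11 2-(tert-butoxycarbonyl)butanoic acid (racemic), via lithium ester enolate 10 (not isolated)
Conditions: LiN(i-Pr)2 (1.1 equiv), THF, −78 °C; CO2 (gas), −78 °C to 0 °C; cold 1 M HCl
Reagents that add atoms: carbon dioxide, O=C=O
Why: Carboxylation of an ester enolate; the tert-butyl ester suppresses self-condensation, and the new stereocentre is formed racemic, which is immaterial because it is removed in step 15.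

Step 6
Reactants: 8 1-[2,4-bis(benzyloxy)-3-hydroxy-6-pentylphenyl]ethan-1-one; 11 2-(tert-butoxycarbonyl)butanoic acid
Product: 12 1-[3-acetyl-2,6-bis(benzyloxy)-4-pentylphenyl] 3-tert-butyl 2-ethylpropanedioate (racemic)
Conditions: DCC (1.1 equiv), DMAP (10 mol %), CH2Cl2, 0 °C to rt
Reagents that add atoms: none
Why: Steglich esterification; carbodiimide activation of a malonic half acid gives a very reactive acylating species, so the two ortho substituents of 8 should not block O-acylation. The acetyl group is meta to the new acyloxy group, so no Baker–Venkataraman acyl shift can follow.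

Step 7
Reactants: 13 5-methoxybenzene-1,3-diol
Product: 14 3-methoxy-5-{[tri(propan-2-yl)silyl]oxy}phenol
Conditions: i-Pr3SiCl (1.0 equiv), imidazole, DMF, 0 °C to rt
Reagents that add atoms: chlorotri(propan-2-yl)silane, CC(C)[Si](Cl)(C(C)C)C(C)C
Why: Monosilylation of a symmetric diol gives a statistical mixture from which 14 is separated and the diol and bis-ether are recycled; the bulky silyl ether is chosen because it neither directs lithiation nor allows it next to itself.

Step 8
Reactants: 14 3-methoxy-5-{[tri(propan-2-yl)silyl]oxy}phenol
Product: 15 3-methoxy-5-{[tri(propan-2-yl)silyl]oxy}phenyl diethylcarbamate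
Conditions: Et2NCOCl (1.3 equiv), Et3N, DMAP (10 mol %), MeCN, 60 °C
Reagents that add atoms: N,N-diethylcarbamoyl chloride, CCN(CC)C(Cl)=O
Why: O-carbamoylation of a phenol; it places the strongest ortho-directing group on the oxygen that will later carry the triflate.

Step 9
Reactants: 15 3-methoxy-5-{[tri(propan-2-yl)silyl]oxy}phenyl diethylcarbamate
Product: 17 3-methoxy-5-{[tri(propan-2-yl)silyl]oxy}-2-(trimethylsilyl)phenyl diethylcarbamate, via ortho-lithiated carbamate 16 (not isolated)
Conditions: s-BuLi (1.2 equiv), TMEDA, THF, −78 °C, 1 h; Me3SiCl, −78 °C to rt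
Reagents that add atoms: chlorotrimethylsilane, C[Si](C)(C)Cl
Why: Directed ortho-metalation; carbamate and methoxy group cooperate at the carbon between them, while the other two ring positions lie beside the shielding silyl ether. At −78 °C the anionic ortho-Fries shift of 16 is slow and Me3SiCl traps it.

Step 10
Reactants: 17 3-methoxy-5-{[tri(propan-2-yl)silyl]oxy}-2-(trimethylsilyl)phenyl diethylcarbamate
Product: 19 5-(benzyloxy)-3-methoxy-2-(trimethylsilyl)phenyl diethylcarbamate, via ammonium phenolate 18 (not isolated)
Conditions: Bu4NF (1.05 equiv), THF, 0 °C, 15 min; then BnBr (1.5 equiv), 0 °C to rt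
Reagents that add atoms: benzyl bromide, BrCc1ccccc1
Why: Fluoride cleaves the aryl O–Si bond within minutes at 0 °C, much faster than the unactivated aryl C–Si bond, and phenolate 18 is benzylated in the same flask (Williamson); the diethylcarbamate has no N–H and is inert to fluoride and phenolate.

Step 11
Reactants: 19 5-(benzyloxy)-3-methoxy-2-(trimethylsilyl)phenyl diethylcarbamate
Product: 20 5-(benzyloxy)-3-methoxy-2-(trimethylsilyl)phenol
Conditions: LiAlH4 (2 equiv), THF, 0 °C to 50 °C; then H2O, 15% NaOH
Reagents that add atoms: none
Why: Reductive cleavage of an aryl carbamate by hydride addition to the carbonyl and loss of the aryloxide; benzyl ether, methyl ether and the aryl–silicon bond are inert to LiAlH4.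

Step 12
Reactants: 20 5-(benzyloxy)-3-methoxy-2-(trimethylsilyl)phenol
Product: 21 5-(benzyloxy)-3-methoxy-2-(trimethylsilyl)phenyl trifluoromethanesulfonate
Conditions: Tf2O (1.2 equiv), pyridine, CH2Cl2, 0 °C
Reagents that add atoms: trifluoromethanesulfonic anhydride, O=S(=O)(OS(=O)(=O)C(F)(F)F)C(F)(F)F
Why: O-sulfonylation of a phenol; without fluoride the ortho-silyl triflate is stable to pyridine at 0 °C.

Step 13
Reactants: 12 1-[3-acetyl-2,6-bis(benzyloxy)-4-pentylphenyl] 3-tert-butyl 2-ethylpropanedioate; 21 5-(benzyloxy)-3-methoxy-2-(trimethylsilyl)phenyl trifluoromethanesulfonate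
Product: 24 3-acetyl-2,6-bis(benzyloxy)-4-pentylphenyl 4-(benzyloxy)-2-(1-tert-butoxy-1-oxobutan-2-yl)-6-methoxybenzoate (racemic at the benzylic carbon), via aryne 22 (not isolated), via cesium benzocyclobutenolate 23 (not isolated)
Conditions: CsF (3 equiv), MeCN, 60 °C, 21 (1.5 equiv) added over 2 h
Reagents that add atoms: none
Why: Proposed new method: fluoride removes the trimethylsilyl group of 21 with loss of triflate to give aryne 22, and the basic medium converts 12 into its cesium enolate, whose carbon adds to the aryne carbon meta to the methoxy group (the future C6 of ring B) because the inductively withdrawing methoxy group polarises the distorted aryne and stabilises the carbanion developing at the neighbouring carbon (the future C1). That carbanion attacks the aryl ester carbonyl in a 4-exo-trig closure to give benzocyclobutenolate 23, which reopens by cleavage of the former Cα–C(=O) bond with release of ring strain to a tert-butyl ester enolate that is protonated to 24, so the net change is insertion of the aryne into the Cα–C(=O) σ bond with formation of C6–Cα and C1–C(=O) of ring B. The closest known reaction type is the fluoride-induced acyl-alkylation of arynes with β-ketoesters and dialkyl malonates; an aryl ester as the migrating acyl group of an α-substituted mixed malonate lies outside it. No ring remains closed: the only ring formed is the four-membered ring of 23, closed in the 4-exo mode and opened again. The benzylic stereocentre forms without control, so 24 is racemic, and the centre is removed in step 15. Regioselectivity of addition is secured by the 3-methoxy group of 22, the 5-benzyloxy group being too remote to oppose it. The choice of the aryl ester over the tert-butyl ester carbonyl rests on its higher electrophilicity and on the bulk of the tert-butyl group, and C–C cleavage of 23 is expected to outrun loss of the ring A aryloxide because only the former releases the strain of the four-membered ring. The acetyl group is too weakly acidic for CsF and is meta to the acyloxy group, so neither ketone arylation nor an acyl shift is expected, and slow addition of 21 keeps the aryne concentration low so that the enolate captures it.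

Step 14
Reactants: 24 3-acetyl-2,6-bis(benzyloxy)-4-pentylphenyl 4-(benzyloxy)-2-(1-tert-butoxy-1-oxobutan-2-yl)-6-methoxybenzoate
Product: 25 2-[2-{[3-acetyl-2,6-bis(benzyloxy)-4-pentylphenoxy]carbonyl}-5-(benzyloxy)-3-methoxyphenyl]butanoic acid (racemic)
Conditions: CF3CO2H, CH2Cl2 (1:4), 0 °C to rt, N2 sweep
Reagents that add atoms: none
Why: Acidolysis of a tert-butyl ester by loss of the tert-butyl cation; the aryl ester, the benzyl ethers and the ketone should tolerate a short exposure, and the gas sweep removes the alkene before it can alkylate the electron-rich rings.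

Step 15
Reactants: 25 2-[2-{[3-acetyl-2,6-bis(benzyloxy)-4-pentylphenoxy]carbonyl}-5-(benzyloxy)-3-methoxyphenyl]butanoic acid
Product: 26 3-acetyl-2,6-bis(benzyloxy)-4-pentylphenyl 4-(benzyloxy)-2-methoxy-6-propylbenzoate
Conditions: 9-mesityl-10-phenylacridinium tetrafluoroborate (5 mol %), PhSSPh (10 mol %), i-Pr2NEt (20 mol %), CF3CH2OH/CH2Cl2, 450 nm LEDs, rt
Reagents that add atoms: none
Why: Photoredox hydrodecarboxylation, an established reaction of α-arylalkanoic acids: the excited acridinium oxidises the carboxylate, CO2 is lost, and the secondary benzylic radical takes a hydrogen atom from thiophenol formed from the disulfide. The stereocentre disappears and the propyl group results without base strong enough to touch the aryl ester.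

Step 16
Reactants: 26 3-acetyl-2,6-bis(benzyloxy)-4-pentylphenyl 4-(benzyloxy)-2-methoxy-6-propylbenzoate
Product: 27 3-acetyl-2,6-dihydroxy-4-pentylphenyl 4-hydroxy-2-methoxy-6-propylbenzoate (CNP0112527.0)
Conditions: H2 (1 atm), 10% palladium on carbon (Pd/C), EtOAc, rt
Reagents that add atoms: none
Why: Hydrogenolysis of three aryl benzyl ethers under neutral conditions; the ketone with two ortho substituents and the hindered aryl ester are not reduced at 1 atm, and no base is present that could move the acyl group to a flanking phenol.

## Compound list

1 | olivetol (5-pentylbenzene-1,3-diol) | CCCCCc1cc(O)cc(O)c1 | starting material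
2 | 1,3-bis(benzyloxy)-5-pentylbenzene | CCCCCc1cc(OCc2ccccc2)cc(OCc2ccccc2)c1 | intermediate
3 | [2,6-bis(benzyloxy)-4-pentylphenyl]lithium | [Li]c1c(OCc2ccccc2)cc(CCCCC)cc1OCc1ccccc1 | intermediate (not isolated)
4 | dimethyl [2,6-bis(benzyloxy)-4-pentylphenyl]boronate | COB(OC)c1c(OCc2ccccc2)cc(CCCCC)cc1OCc1ccccc1 | intermediate (not isolated)
5 | 2,6-bis(benzyloxy)-4-pentylphenol | CCCCCc1cc(OCc2ccccc2)c(O)c(OCc2ccccc2)c1 | intermediate
6 | 2,6-bis(benzyloxy)-3-bromo-4-pentylphenol | CCCCCc1cc(OCc2ccccc2)c(O)c(OCc2ccccc2)c1Br | intermediate
7 | 2,6-bis(benzyloxy)-3-(1-ethoxyethenyl)-4-pentylphenol | CCCCCc1cc(OCc2ccccc2)c(O)c(OCc2ccccc2)c1C(=C)OCC | intermediate (not isolated)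
8 | 1-[2,4-bis(benzyloxy)-3-hydroxy-6-pentylphenyl]ethan-1-one | CCCCCc1cc(OCc2ccccc2)c(O)c(OCc2ccccc2)c1C(C)=O | intermediate
9 | tert-butyl butanoate | CCCC(=O)OC(C)(C)C | starting material
10 | lithium 1-tert-butoxybut-1-en-1-olate (double-bond geometry immaterial) | CCC=C(O[Li])OC(C)(C)C | intermediate (not isolated)
11 | 2-(tert-butoxycarbonyl)butanoic acid (racemic) | CCC(C(=O)O)C(=O)OC(C)(C)C | intermediate
12 | 1-[3-acetyl-2,6-bis(benzyloxy)-4-pentylphenyl] 3-tert-butyl 2-ethylpropanedioate (racemic) | CCCCCc1cc(OCc2ccccc2)c(OC(=O)C(CC)C(=O)OC(C)(C)C)c(OCc2ccccc2)c1C(C)=O | intermediate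
13 | 5-methoxybenzene-1,3-diol | COc1cc(O)cc(O)c1 | starting material
14 | 3-methoxy-5-{[tri(propan-2-yl)silyl]oxy}phenol | COc1cc(O)cc(O[Si](C(C)C)(C(C)C)C(C)C)c1 | intermediate
15 | 3-methoxy-5-{[tri(propan-2-yl)silyl]oxy}phenyl diethylcarbamate | CCN(CC)C(=O)Oc1cc(OC)cc(O[Si](C(C)C)(C(C)C)C(C)C)c1 | intermediate
16 | {2-[(diethylcarbamoyl)oxy]-6-methoxy-4-{[tri(propan-2-yl)silyl]oxy}phenyl}lithium | CCN(CC)C(=O)Oc1cc(O[Si](C(C)C)(C(C)C)C(C)C)cc(OC)c1[Li] | intermediate (not isolated)
17 | 3-methoxy-5-{[tri(propan-2-yl)silyl]oxy}-2-(trimethylsilyl)phenyl diethylcarbamate | CCN(CC)C(=O)Oc1cc(O[Si](C(C)C)(C(C)C)C(C)C)cc(OC)c1[Si](C)(C)C | intermediate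
18 | tetrabutylammonium 3-[(diethylcarbamoyl)oxy]-5-methoxy-4-(trimethylsilyl)phenolate | CCCC[N+](CCCC)(CCCC)CCCC.CCN(CC)C(=O)Oc1cc([O-])cc(OC)c1[Si](C)(C)C | intermediate (not isolated)
19 | 5-(benzyloxy)-3-methoxy-2-(trimethylsilyl)phenyl diethylcarbamate | CCN(CC)C(=O)Oc1cc(OCc2ccccc2)cc(OC)c1[Si](C)(C)C | intermediate
20 | 5-(benzyloxy)-3-methoxy-2-(trimethylsilyl)phenol | COc1cc(OCc2ccccc2)cc(O)c1[Si](C)(C)C | intermediate
21 | 5-(benzyloxy)-3-methoxy-2-(trimethylsilyl)phenyl trifluoromethanesulfonate | COc1cc(OCc2ccccc2)cc(OS(=O)(=O)C(F)(F)F)c1[Si](C)(C)C | intermediate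
22 | 5-(benzyloxy)-3-methoxy-1,2-didehydrobenzene (5-(benzyloxy)-3-methoxybenzyne) | COC1=CC(OCc2ccccc2)=CC#C1 | intermediate (not isolated)
23 | cesium 7-[3-acetyl-2,6-bis(benzyloxy)-4-pentylphenoxy]-3-(benzyloxy)-8-(tert-butoxycarbonyl)-8-ethyl-5-methoxybicyclo[4.2.0]octa-1,3,5-trien-7-olate (racemic, both diastereomers) | COc1cc(OCc2ccccc2)cc2c1C([O-])(Oc1c(OCc3ccccc3)cc(CCCCC)c(C(C)=O)c1OCc1ccccc1)C2(CC)C(=O)OC(C)(C)C.[Cs+] | intermediate (not isolated)
24 | 3-acetyl-2,6-bis(benzyloxy)-4-pentylphenyl 4-(benzyloxy)-2-(1-tert-butoxy-1-oxobutan-2-yl)-6-methoxybenzoate (racemic) | CCCCCc1cc(OCc2ccccc2)c(OC(=O)c2c(C(CC)C(=O)OC(C)(C)C)cc(OCc3ccccc3)cc2OC)c(OCc2ccccc2)c1C(C)=O | intermediate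
25 | 2-[2-{[3-acetyl-2,6-bis(benzyloxy)-4-pentylphenoxy]carbonyl}-5-(benzyloxy)-3-methoxyphenyl]butanoic acid (racemic) | CCCCCc1cc(OCc2ccccc2)c(OC(=O)c2c(C(CC)C(=O)O)cc(OCc3ccccc3)cc2OC)c(OCc2ccccc2)c1C(C)=O | intermediate
26 | 3-acetyl-2,6-bis(benzyloxy)-4-pentylphenyl 4-(benzyloxy)-2-methoxy-6-propylbenzoate | CCCCCc1cc(OCc2ccccc2)c(OC(=O)c2c(CCC)cc(OCc3ccccc3)cc2OC)c(OCc2ccccc2)c1C(C)=O | intermediate
27 | 3-acetyl-2,6-dihydroxy-4-pentylphenyl 4-hydroxy-2-methoxy-6-propylbenzoate | CCCCCc1cc(O)c(OC(=O)c2c(CCC)cc(O)cc2OC)c(O)c1C(C)=O | target

## Step count and risk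

Total: 16 steps. Longest linear sequence: 10 steps (13 to 27, steps 7 to 12 and 13 to 16). The ring A branch is 9 steps linear (steps 1 to 4, 6, 13 to 16), and the half acid 11 takes one step.

**Step 13 (key step, proposed new method).** Three processes are most likely to go wrong:
- E1cB loss of the ring A aryloxide from the enolate of 12, followed by capture of the aryne by that aryloxide.
- Protonation of the aryl carbanion before the 4-exo closure, which gives plain α-arylation.
- Expulsion of the aryloxide from 23 in place of C–C cleavage.

All three stem from the aryl ester being both the acyl donor and a leaving group.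

Fallback in known chemistry, setting out from 21 and coming back at 26:
- Insertion of 22, generated from 21 with CsF in MeCN, into commercial diethyl ethylmalonate, a dialkyl malonate of the established substrate class, would give ethyl 4-(benzyloxy)-2-(1-ethoxy-1-oxobutan-2-yl)-6-methoxybenzoate F1.
- KOH in aqueous DMSO at 100 °C would hydrolyse both esters to 4-(benzyloxy)-2-(1-carboxypropyl)-6-methoxybenzoic acid F2.
- Hydrodecarboxylation under the conditions of step 15, which oxidise the alkyl carboxylate and leave the benzoic acid in place, would give 4-(benzyloxy)-2-methoxy-6-propylbenzoic acid F3.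
- Oxalyl chloride with catalytic DMF would give 4-(benzyloxy)-2-methoxy-6-propylbenzoyl chloride F4, and F4 with 8, Et3N and DMAP in CH2Cl2 would give 26.

This brings back the acylation between two hindered partners that the insertion avoids, which is why it is the reserve. Steps 5, 6 and 14 would not be needed.

**Step 15.** Unproductive oxidation of the alkoxy-rich arenes by the excited acridinium, or dimerisation and oxygen trapping of the benzylic radical in place of hydrogen transfer, could stall the decarboxylation. Fallback from 25 to 26 by Barton reductive decarboxylation: 25 with 1-hydroxypyridine-2(1H)-thione and DCC in CH2Cl2 in the dark would give 2-sulfanylidenepyridin-1(2H)-yl 2-[2-{[3-acetyl-2,6-bis(benzyloxy)-4-pentylphenoxy]carbonyl}-5-(benzyloxy)-3-methoxyphenyl]butanoate F5, and visible-light irradiation of F5 with t-BuSH would give 26.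

**Step 4.** Oxidative addition of zerovalent palladium into an electron-rich C–Br bond with two ortho substituents may be slow, so that protodebromination or stannane homocoupling takes over. Fallback from 6 to 8 by halogen–lithium exchange: MeLi (1 equiv) then t-BuLi (2 equiv) in THF at −78 °C would give lithium 2,6-bis(benzyloxy)-3-lithio-4-pentylphenolate F6, which with N-methoxy-N-methylacetamide and aqueous acid work-up would give 8.

**Step 9.** Incomplete lithiation, or carbamoyl migration to carbon (anionic ortho-Fries shift) before silylation, would lower the return of 17. Fallback from 14 to 17 by bromination and silyl migration: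
- NBS with catalytic i-Pr2NH in CH2Cl2 (amine-mediated ortho-bromination, the other ortho site being shielded by the silyl ether) would give 2-bromo-3-methoxy-5-{[tri(propan-2-yl)silyl]oxy}phenol F7.
- Hexamethyldisilazane would give [2-bromo-3-methoxy-5-{[tri(propan-2-yl)silyl]oxy}phenoxy]trimethylsilane F8.
- n-BuLi in THF at −78 °C would effect bromine–lithium exchange and a 1,3 O-to-C silyl shift (retro-Brook) to lithium 3-methoxy-5-{[tri(propan-2-yl)silyl]oxy}-2-(trimethylsilyl)phenolate F9.
- Et2NCOCl would convert F9 into 17.

**Step 2.** Deprotonation of a benzylic OCH2 group followed by 1,2-Wittig rearrangement could compete with ring lithiation. Fallback from 1 to 4 by halogen–magnesium exchange: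
- I2 and NaHCO3 in aqueous THF at 0 °C would give 2-iodo-5-pentylbenzene-1,3-diol F10, iodination of resorcinols under these conditions going between the hydroxyl groups.
- BnBr and K2CO3 in DMF would give 1,3-bis(benzyloxy)-2-iodo-5-pentylbenzene F11.
- i-PrMgCl·LiCl in THF at −20 °C would give [2,6-bis(benzyloxy)-4-pentylphenyl]magnesium chloride F12.
- B(OMe)3 would convert F12 into 4, which is oxidised to 5 as in step 2.

## Further compounds

F1 | step 13 | ethyl 4-(benzyloxy)-2-(1-ethoxy-1-oxobutan-2-yl)-6-methoxybenzoate (racemic) | CCOC(=O)C(CC)c1cc(OCc2ccccc2)cc(OC)c1C(=O)OCC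
F2 | step 13 | 4-(benzyloxy)-2-(1-carboxypropyl)-6-methoxybenzoic acid (racemic) | CCC(C(=O)O)c1cc(OCc2ccccc2)cc(OC)c1C(=O)O
F3 | step 13 | 4-(benzyloxy)-2-methoxy-6-propylbenzoic acid | CCCc1cc(OCc2ccccc2)cc(OC)c1C(=O)O
F4 | step 13 | 4-(benzyloxy)-2-methoxy-6-propylbenzoyl chloride | CCCc1cc(OCc2ccccc2)cc(OC)c1C(Cl)=O
F5 | step 15 | 2-sulfanylidenepyridin-1(2H)-yl 2-[2-{[3-acetyl-2,6-bis(benzyloxy)-4-pentylphenoxy]carbonyl}-5-(benzyloxy)-3-methoxyphenyl]butanoate (racemic) | CCCCCc1cc(OCc2ccccc2)c(OC(=O)c2c(C(CC)C(=O)ON3C=CC=CC3=S)cc(OCc3ccccc3)cc2OC)c(OCc2ccccc2)c1C(C)=O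
F6 | step 4 | lithium 2,6-bis(benzyloxy)-3-lithio-4-pentylphenolate | CCCCCc1cc(OCc2ccccc2)c(O[Li])c(OCc2ccccc2)c1[Li]
F7 | step 9 | 2-bromo-3-methoxy-5-{[tri(propan-2-yl)silyl]oxy}phenol | COc1cc(O[Si](C(C)C)(C(C)C)C(C)C)cc(O)c1Br
F8 | step 9 | [2-bromo-3-methoxy-5-{[tri(propan-2-yl)silyl]oxy}phenoxy]trimethylsilane | COc1cc(O[Si](C(C)C)(C(C)C)C(C)C)cc(O[Si](C)(C)C)c1Br
F9 | step 9 | lithium 3-methoxy-5-{[tri(propan-2-yl)silyl]oxy}-2-(trimethylsilyl)phenolate | COc1cc(O[Si](C(C)C)(C(C)C)C(C)C)cc(O[Li])c1[Si](C)(C)C
F10 | step 2 | 2-iodo-5-pentylbenzene-1,3-diol | CCCCCc1cc(O)c(I)c(O)c1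
F11 | step 2 | 1,3-bis(benzyloxy)-2-iodo-5-pentylbenzene | CCCCCc1cc(OCc2ccccc2)c(I)c(OCc2ccccc2)c1
F12 | step 2 | [2,6-bis(benzyloxy)-4-pentylphenyl]magnesium chloride | CCCCCc1cc(OCc2ccccc2)c([Mg]Cl)c(OCc2ccccc2)c1
A1 | alternative 1 | 3-acetyl-2,6-dihydroxy-4-pentylphenyl 4-(benzyloxy)-2-methoxy-6-propylbenzoate | CCCCCc1cc(O)c(OC(=O)c2c(CCC)cc(OCc3ccccc3)cc2OC)c(O)c1C(C)=O
A2 | alternative 1 | 1-methoxy-1,3-bis[(trimethylsilyl)oxy]buta-1,3-dien-2-yl 4-(benzyloxy)-2-methoxy-6-propylbenzoate (double-bond geometry unspecified) | COC(O[Si](C)(C)C)=C(OC(=O)c1c(CCC)cc(OCc2ccccc2)cc1OC)C(=C)O[Si](C)(C)C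
A3 | alternative 1 | non-3-yn-2-one | CCCCCC#CC(C)=O
A4 | alternative 1 | 4-(benzyloxy)-2-methoxy-6-propylbenzoic acid | CCCc1cc(OCc2ccccc2)cc(OC)c1C(=O)O
A5 | alternative 2 | 3-acetyl-2,6-bis(benzyloxy)-4-pentylphenyl 4-hydroxy-2-methoxy-6-propylbenzoate | CCCCCc1cc(OCc2ccccc2)c(OC(=O)c2c(CCC)cc(O)cc2OC)c(OCc2ccccc2)c1C(C)=O
A6 | alternative 2 | 3-acetyl-2,6-bis(benzyloxy)-4-pentylphenyl hex-2-ynoate | CCCCCc1cc(OCc2ccccc2)c(OC(=O)C#CCCC)c(OCc2ccccc2)c1C(C)=O
A7 | alternative 2 | 1,1-dimethoxy-3-(trimethylsilyloxy)buta-1,3-diene | COC(OC)=CC(=C)O[Si](C)(C)C
A8 | alternative 3 | 3-acetyl-2,6-bis(benzyloxy)-4-pentylphenyl 2,4-dihydroxy-6-propylbenzoate | CCCCCc1cc(OCc2ccccc2)c(OC(=O)c2c(CCC)cc(O)cc2O)c(OCc2ccccc2)c1C(C)=O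
A9 | alternative 3 | 6-(2,4-dioxoheptyl)-2,2-dimethyl-4H-1,3-dioxin-4-one | CCCC(=O)CC(=O)CC1=CC(=O)OC(C)(C)O1
A10 | alternative 3 | 3-acetyl-2,6-bis(benzyloxy)-4-pentylphenyl 3,5,7-trioxodecanoate | CCCCCc1cc(OCc2ccccc2)c(OC(=O)CC(=O)CC(=O)CC(=O)CCC)c(OCc2ccccc2)c1C(C)=O
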